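**Retrosynthetic overview**
- Selaginellin U ⇐ BBr3 demethylation and dehydration of a tetra-O-methyl triaryl carbinol ⇐ twofold addition of 4-methoxyphenyllithium to a ring A methyl benzoate whose ester carbon is C7; the C2 alkyne ⇐ Sonogashira coupling of a C2 aryl triflate with 4-ethynylanisole.
- Feature used: ring A carries methyl on C1, the alkyne on C2, C7 on C3, ring B on C4 and hydrogen on C5 and C6. C3–C6 with their substituents map onto C3–C6 of a 4-(4-methoxyphenyl)-3-carbomethoxy-2-pyrone, and C1–C2 are the two sp carbons of 1-ethoxypropyne, whose OEt becomes the handle for the alkyne.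
- Ring A ⇐ inverse-electron-demand [4+2] of that pyrone with the ynol ether (bonds C1–C6 and C2–C3), then retro-[4+2] loss of CO2.
- Pyrone ⇐ acid lactonisation of the Knoevenagel adduct of dimethyl malonate with 3,3-dimethoxy-1-(4-methoxyphenyl)propan-1-one ⇐ formylation and acetalisation of 4'-methoxyacetophenone.
- Ring order: pyrone ring (step 4), then ring A (step 5); the four oxygenated aryl rings are bought as anisyl units; the target has no stereocentre.

Key step: step 5

Assumption: ring A is numbered C1 (methyl), C2 (alkynyl), C3 (bearing C7, the quinone methide carbon), C4 (bearing ring B), C5 and C6 (CH); 1-ethoxyprop-1-yne, 4-ethynylanisole and 4-bromoanisole are taken as purchased.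

**Route**

Step 1
Reactants: 1 4'-methoxyacetophenone; 2 methyl formate
Product: 3 sodium (Z)-3-(4-methoxyphenyl)-3-oxoprop-1-en-1-olate
Conditions: NaOMe, HCO2Me (excess), Et2O, 0 °C to rt; salt collected by filtration
Reagents that add atoms: sodium methoxide, C[O-].[Na+]
Why: Crossed Claisen condensation (formylation) of the methyl ketone enolate on methyl formate, driven to completion because the product precipitates as its chelated sodium enolate.

Step 2
Reactants: 3 sodium (Z)-3-(4-methoxyphenyl)-3-oxoprop-1-en-1-olate
Product: 4 3,3-dimethoxy-1-(4-methoxyphenyl)propan-1-one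
Conditions: anhydrous HCl in MeOH, −10 °C to rt; then NaHCO3
Reagents that add atoms: methanol, CO
Why: Acid-catalysed acetalisation, in which the aldehyde carbon of the liberated β-keto aldehyde is far more electrophilic than the anisoyl ketone and is masked selectively as the dimethyl acetal before it can self-condense.

Step 3
Reactants: 4 3,3-dimethoxy-1-(4-methoxyphenyl)propan-1-one; 5 dimethyl malonate
Product: 6 dimethyl 2-[3,3-dimethoxy-1-(4-methoxyphenyl)propylidene]malonate
Conditions: TiCl4, pyridine, THF, 0 °C to rt
Reagents that add atoms: none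
Why: Knoevenagel condensation under Lehnert conditions, where TiCl4 activates the aryl ketone and binds the water formed while excess pyridine generates the titanium malonate enolate and tempers the Lewis acid towards the acetal; the symmetrical malonate end leaves no alkene geometry to control.

Step 4
Reactants: 6 dimethyl 2-[3,3-dimethoxy-1-(4-methoxyphenyl)propylidene]malonate
Product: 8 methyl 4-(4-methoxyphenyl)-2-oxo-2H-pyran-3-carboxylate, via aldehyde 7 (not isolated)
Conditions: 88% aqueous HCO2H, 70 °C
Reagents that add atoms: water, O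
Why: Acetal hydrolysis followed by enol lactonisation, in which aldehyde 7 enolises into conjugation with the alkylidene malonate and its enol oxygen acylates on the ester that is necessarily cis to it, expelling methanol to give the 2-pyrone.

Step 5
Reactants: 8 methyl 4-(4-methoxyphenyl)-2-oxo-2H-pyran-3-carboxylate; 9 1-ethoxyprop-1-yne
Product: 11 methyl 2-ethoxy-6-(4-methoxyphenyl)-3-methylbenzoate, via bridged lactone 10 (not isolated)
Conditions: 9 (3–5 equiv), toluene, 80 °C, sealed tube
Reagents that add atoms: none
Why: Diels–Alder reaction with inverse electron demand followed by cycloreversion: the lactone carbonyl and the C3 ester make pyrone 8 an electron-poor diene, and the HOMO of the ynol ether adds across C3 and C6 in an asynchronous [4+2] to give the 2-oxabicyclo[2.2.2]octadienone 10, which expels CO2 by retro-[4+2] below the reaction temperature. The closest known chemistry is the benzannulation of 3-carbomethoxy-2-pyrones with ketene acetals, ynamines and other electron-rich alkynes. Ring A is closed by this intermolecular cycloaddition, which forms C1–C6 and C2–C3 (ring A numbering) in one operation, and it arrives aromatic because the alkyne supplies the third double bond. No stereocentre remains, since the two bridgehead centres of 10 are destroyed when CO2 leaves. The step needs regioselectivity only: C6 of the pyrone is the unhindered δ-terminus of a doubly activated dienoate and its most electrophilic site, while the methyl-bearing carbon of EtO–C≡C–Me is the nucleophilic one, so bonding leads from that carbon to C6 and the oxygen-stabilised carbon then closes onto the ester-stabilised C3. This places OEt beside the ester and methyl beside OEt, as ring A requires.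

Step 6
Reactants: 11 methyl 2-ethoxy-6-(4-methoxyphenyl)-3-methylbenzoate
Product: 12 methyl 2-hydroxy-6-(4-methoxyphenyl)-3-methylbenzoate
Conditions: BCl3 (1.5 equiv), CH2Cl2, −78 to 0 °C; then H2O
Reagents that add atoms: none
Why: Chelation-directed ether cleavage, in which BCl3 held between the ester carbonyl and the ortho ethoxy oxygen delivers chloride to the ethyl group, whereas the remote anisole ether has no neighbouring carbonyl and should survive at this temperature.

Step 7
Reactants: 12 methyl 2-hydroxy-6-(4-methoxyphenyl)-3-methylbenzoate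
Product: 13 methyl 6-(4-methoxyphenyl)-3-methyl-2-(trifluoromethanesulfonyloxy)benzoate
Conditions: Tf2O, pyridine, CH2Cl2, 0 °C to rt
Reagents that add atoms: trifluoromethanesulfonic anhydride, O=S(=O)(OS(=O)(=O)C(F)(F)F)C(F)(F)F
Why: O-Sulfonylation of the phenol gives the aryl triflate, which the ortho ester makes electron-poor and therefore reactive in oxidative addition.

Step 8
Reactants: 13 methyl 6-(4-methoxyphenyl)-3-methyl-2-(trifluoromethanesulfonyloxy)benzoate; 14 4-ethynylanisole
Product: 15 methyl 6-(4-methoxyphenyl)-2-[(4-methoxyphenyl)ethynyl]-3-methylbenzoate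
Conditions: Pd(PPh3)2Cl2 (5 mol%), CuI (10 mol%), Et3N, DMF, 70 °C
Reagents that add atoms: none
Why: Sonogashira coupling, in which zerovalent palladium inserts into the activated C–OTf bond, the copper acetylide of 14 transmetalates and reductive elimination forms the C2–alkynyl bond, the slim linear alkyne tolerating the two ortho substituents.

Step 9
Reactants: 15 methyl 6-(4-methoxyphenyl)-2-[(4-methoxyphenyl)ethynyl]-3-methylbenzoate; 16 4-bromoanisole
Product: 19 bis(4-methoxyphenyl){6-(4-methoxyphenyl)-2-[(4-methoxyphenyl)ethynyl]-3-methylphenyl}methanol, via 4-methoxyphenyllithium 17 (not isolated), via diaryl ketone 18 (not isolated)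
Conditions: 16 (3.3 equiv), n-BuLi (3.0 equiv), THF, −78 °C; then 15, −78 to 0 °C; H2O quench
Reagents that add atoms: none
Why: Bromine–lithium exchange followed by double 1,2-addition of an aryllithium to an ester, in which the first adduct collapses to ketone 18, which has no α-hydrogen and is more electrophilic than the ester, so it takes the second aryllithium, while the diaryl alkyne is inert to aryllithiums at low temperature.

Step 10
Reactants: 19 bis(4-methoxyphenyl){6-(4-methoxyphenyl)-2-[(4-methoxyphenyl)ethynyl]-3-methylphenyl}methanol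
Product: 21 Selaginellin U, via tetraphenol carbinol 20 (not isolated)
Conditions: BBr3 (excess), CH2Cl2, −78 °C to rt; then H2O, NaHCO3
Reagents that add atoms: none
Why: Lewis acid ether cleavage removes all four methyl groups, and the 4-hydroxyphenyl carbinol 20 then loses water through its stabilised triarylmethyl cation to the para-quinone methide; the two aryl groups on C7 are identical, so only one product can form.

**Compound list**
1 | 4'-methoxyacetophenone | CC(=O)c1ccc(OC)cc1 | starting material
2 | methyl formate | COC=O | starting material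
3 | sodium (Z)-3-(4-methoxyphenyl)-3-oxoprop-1-en-1-olate | [Na+].[O-]/C=C\C(=O)c1ccc(OC)cc1 | intermediate
4 | 3,3-dimethoxy-1-(4-methoxyphenyl)propan-1-one | COC(OC)CC(=O)c1ccc(OC)cc1 | intermediate
5 | dimethyl malonate | COC(=O)CC(=O)OC | starting material
6 | dimethyl 2-[3,3-dimethoxy-1-(4-methoxyphenyl)propylidene]malonate | COC(=O)C(C(=O)OC)=C(CC(OC)OC)c1ccc(OC)cc1 | intermediate
7 | dimethyl 2-[1-(4-methoxyphenyl)-3-oxopropylidene]malonate (aldehyde, not isolated) | COC(=O)C(C(=O)OC)=C(CC=O)c1ccc(OC)cc1 | intermediate
8 | methyl 4-(4-methoxyphenyl)-2-oxo-2H-pyran-3-carboxylate | COC(=O)C1=C(C=COC1=O)c1ccc(OC)cc1 | intermediate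
9 | 1-ethoxyprop-1-yne | CCOC#CC | starting material
10 | methyl 8-ethoxy-5-(4-methoxyphenyl)-7-methyl-3-oxo-2-oxabicyclo[2.2.2]octa-5,7-diene-4-carboxylate (racemic, one enantiomer drawn, not isolated) | COC(=O)[C@]12C(=O)O[C@H](C=C1c1ccc(OC)cc1)C(C)=C2OCC | intermediate
11 | methyl 2-ethoxy-6-(4-methoxyphenyl)-3-methylbenzoate | CCOc1c(C)ccc(-c2ccc(OC)cc2)c1C(=O)OC | intermediate
12 | methyl 2-hydroxy-6-(4-methoxyphenyl)-3-methylbenzoate | COC(=O)c1c(O)c(C)ccc1-c1ccc(OC)cc1 | intermediate
13 | methyl 6-(4-methoxyphenyl)-3-methyl-2-(trifluoromethanesulfonyloxy)benzoate | COC(=O)c1c(OS(=O)(=O)C(F)(F)F)c(C)ccc1-c1ccc(OC)cc1 | intermediate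
14 | 4-ethynylanisole | C#Cc1ccc(OC)cc1 | starting material
15 | methyl 6-(4-methoxyphenyl)-2-[(4-methoxyphenyl)ethynyl]-3-methylbenzoate | COC(=O)c1c(C#Cc2ccc(OC)cc2)c(C)ccc1-c1ccc(OC)cc1 | intermediate
16 | 4-bromoanisole | COc1ccc(Br)cc1 | starting material
17 | 4-methoxyphenyllithium (not isolated) | [Li]c1ccc(OC)cc1 | intermediate
18 | (4-methoxyphenyl){6-(4-methoxyphenyl)-2-[(4-methoxyphenyl)ethynyl]-3-methylphenyl}methanone (not isolated) | COc1ccc(cc1)C(=O)c1c(C#Cc2ccc(OC)cc2)c(C)ccc1-c1ccc(OC)cc1 | intermediate
19 | bis(4-methoxyphenyl){6-(4-methoxyphenyl)-2-[(4-methoxyphenyl)ethynyl]-3-methylphenyl}methanol | COc1ccc(cc1)C(O)(c1ccc(OC)cc1)c1c(C#Cc2ccc(OC)cc2)c(C)ccc1-c1ccc(OC)cc1 | intermediate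
20 | 4,4'-(hydroxy{6-(4-hydroxyphenyl)-2-[(4-hydroxyphenyl)ethynyl]-3-methylphenyl}methylene)diphenol (not isolated) | Oc1ccc(cc1)C(O)(c1ccc(O)cc1)c1c(C#Cc2ccc(O)cc2)c(C)ccc1-c1ccc(O)cc1 | intermediate
21 | Selaginellin U, 4-[(4-hydroxyphenyl){6-(4-hydroxyphenyl)-2-[(4-hydroxyphenyl)ethynyl]-3-methylphenyl}methylidene]cyclohexa-2,5-dien-1-one | Cc1ccc(-c2ccc(O)cc2)c(C(=C2C=CC(=O)C=C2)c2ccc(O)cc2)c1C#Cc1ccc(O)cc1 | target

**Step count**
Total steps: 10. Longest linear sequence: 10 steps (1 to 21).

**Steps most likely to fail**

1. Step 5. The cycloaddition may be slower than the thermal breakdown of the ynol ether, which loses ethylene by retro-ene reaction to methylketene or oligomerises; the anisyl group at C4 raises the LUMO of the pyrone and slows the addition further. The fallback sets out from pyrone 8 and replaces the alkyne by a ketene acetal, the partner with the most direct precedent for such pyrones. 1,1-Diethoxyprop-1-ene F1 would be made by dehydrobromination of commercial 2-bromo-1,1-diethoxypropane (CCOC(OCC)C(C)Br) with KOtBu in t-BuOH and distilled. Heating 8 with F1 in toluene at 110 °C should give, with the same polarity-controlled orientation, the bridged ketal lactone methyl 8,8-diethoxy-5-(4-methoxyphenyl)-7-methyl-3-oxo-2-oxabicyclo[2.2.2]oct-5-ene-4-carboxylate F2. Loss of CO2 from it gives the diene ketal methyl 6,6-diethoxy-2-(4-methoxyphenyl)-5-methylcyclohexa-1,3-diene-1-carboxylate F3, and elimination of ethanol (thermal, or with a trace of TsOH) aromatises it to ethyl ether 11, where the route is rejoined.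

2. Step 3. TiCl4 may ionise the dimethyl acetal faster than the deactivated aryl ketone condenses; loss of methanol would give a β-methoxy enone that takes the malonate at the wrong carbon. The fallback sets out from ketone 1 and malonate 5 and keeps the acetal out of the titanium step. Condensation of 1 with 5 (TiCl4, pyridine, THF) should give dimethyl 2-[1-(4-methoxyphenyl)ethylidene]malonate F4. Its vinylogous methyl group is then condensed with N,N-dimethylformamide dimethyl acetal (COC(OC)N(C)C, neat, 100 °C) to the dienamine dimethyl 2-[(2E)-3-(dimethylamino)-1-(4-methoxyphenyl)prop-2-en-1-ylidene]malonate F5. AcOH with aqueous HCl at 60 °C hydrolyses the enamine and closes the lactone, returning to the route at pyrone 8.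

3. Step 9. The ester sits between two ortho substituents, so the addition may stall before the first or the second aryl group is in place; on warming, the tertiary lithium alkoxide may also add to the neighbouring alkyne. The fallback sets out from ester 15 and builds C7 stepwise through the far less hindered aldehyde. DIBAL-H (CH2Cl2, −78 to 0 °C) should give {6-(4-methoxyphenyl)-2-[(4-methoxyphenyl)ethynyl]-3-methylphenyl}methanol F6, and Dess–Martin periodinane should give 6-(4-methoxyphenyl)-2-[(4-methoxyphenyl)ethynyl]-3-methylbenzaldehyde F7. Addition of 17 at −78 °C gives racemic (4-methoxyphenyl){6-(4-methoxyphenyl)-2-[(4-methoxyphenyl)ethynyl]-3-methylphenyl}methanol F8, and a second Dess–Martin oxidation gives ketone 18, now isolated. The route is rejoined at 18, which takes one more equivalent of 17, premixed with anhydrous CeCl3 if needed, to give carbinol 19.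

**Further compounds**
F1 | step 5 | 1,1-diethoxyprop-1-ene | CCOC(OCC)=CC
F2 | step 5 | methyl 8,8-diethoxy-5-(4-methoxyphenyl)-7-methyl-3-oxo-2-oxabicyclo[2.2.2]oct-5-ene-4-carboxylate (racemic, C7 epimers) | CCOC1(OCC)C(C)C2C=C(c3ccc(OC)cc3)C1(C(=O)OC)C(=O)O2
F3 | step 5 | methyl 6,6-diethoxy-2-(4-methoxyphenyl)-5-methylcyclohexa-1,3-diene-1-carboxylate (racemic) | CCOC1(OCC)C(C)C=CC(c2ccc(OC)cc2)=C1C(=O)OC
F4 | step 3 | dimethyl 2-[1-(4-methoxyphenyl)ethylidene]malonate | COC(=O)C(C(=O)OC)=C(C)c1ccc(OC)cc1
F5 | step 3 | dimethyl 2-[(2E)-3-(dimethylamino)-1-(4-methoxyphenyl)prop-2-en-1-ylidene]malonate | CN(C)/C=C/C(c1ccc(OC)cc1)=C(C(=O)OC)C(=O)OC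
F6 | step 9 | {6-(4-methoxyphenyl)-2-[(4-methoxyphenyl)ethynyl]-3-methylphenyl}methanol | OCc1c(C#Cc2ccc(OC)cc2)c(C)ccc1-c1ccc(OC)cc1
F7 | step 9 | 6-(4-methoxyphenyl)-2-[(4-methoxyphenyl)ethynyl]-3-methylbenzaldehyde | O=Cc1c(C#Cc2ccc(OC)cc2)c(C)ccc1-c1ccc(OC)cc1
F8 | step 9 | (4-methoxyphenyl){6-(4-methoxyphenyl)-2-[(4-methoxyphenyl)ethynyl]-3-methylphenyl}methanol (racemic) | COc1ccc(cc1)C(O)c1c(C#Cc2ccc(OC)cc2)c(C)ccc1-c1ccc(OC)cc1
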